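## Structural features

The target is a chalcone whose ring A is a phloroglucinol nucleus: C6 carries the (E)-3-(4-hydroxyphenyl)propenoyl chain (ring C at its far end), C5 and C7 carry free hydroxyls that both flank the ketone, and C8 is the only ring CH. Ring A is fused through C4a and C8a to a dihydropyran, ring B, made up of O1, the quaternary gem-dimethyl carbon C2, the carbinol carbon C3 and the benzylic methylene C4; O1 stands para to the acyl carbon on C6. C3 is the only stereocentre, (R), set between quaternary C2 and C4, so there is no relative stereochemistry to control and no neighbouring centre to relay from. The fragile parts are the 2',6'-dihydroxychalcone, which closes to flavanones under acid, base or heat and whose enone does not survive hydrogenation or hydride, and the tertiary alkyl aryl ether O1–C2, which is at risk under the strong Lewis acids needed to cleave methyl ethers. The real difficulties are therefore the lone stereocentre at C3, the placement of O1 para rather than ortho to the C6 carbon on a ring whose three oxygens are otherwise alike, and the timing of phenol deprotection relative to enone formation. The key step uses the fact that C3 bears a hydroxyl and is bonded to benzylic C4: with C4 raised to a ketone, C3–C4 is an acyloin bond, so ring B can be closed by joining an aldehyde carbon on C4a to an aldehyde carbon hung from O1 through C2. In that ketone the same arrangement in space at C3 is called (S), because C4 then outranks C2; it reverts to (R) once C4 is a carbinol or methylene carbon.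

## Logic of the disconnections

20 to 19. No skeletal bond is cut; three O–CH2 acetal bonds on the phenolic oxygens are restored. The reason is that free hydroxyls at C5 and C7 next to an enone cyclise, and the base used to make the enone needs them masked. The gain is that the chalcone can be assembled from fully protected partners. The forward step must be an acetal cleavage mild and brief enough to leave the enone, the tertiary ether and C3 alone, which is why acetal ethers replace methyl ethers throughout.

19 to 16 and 17. The Cα=Cβ bond of the enone is cut (aldol condensation). This is the most dependable way to a chalcone and removes ring C together with the fragile alkene. 16 then holds only rings A and B. The forward step needs base-stable protecting groups, a ketone that can enolise only at its methyl group, and an aldehyde that cannot enolise.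

16 to 12, through 15, 14 and 13. The C(=O)–CH3 bond of 16 is cut (15 from 14 and a methyl nucleophile), and 14, 13 and 12 differ only in the oxidation level of the C6 carbon. A ketone at C6 would not survive the reductions that remove the C4 oxygen and would interfere with the formylation; an ester is inert to both. The forward steps need a hydride small enough to reach a doubly ortho-substituted ester and two oxidations that act on benzylic alcohols only, leaving the C3 carbinol.

12 to 10, through 11. The two C4–H bonds are exchanged for C4–O (alcohol, then ketone). This makes C3–C4 an acyloin bond and exposes the retron for umpolung. The forward deoxygenation must pass through C4 alone, leave the C3–O bond and the acetals intact, and 10 must be reduced promptly because its C3–H is α to a ketone.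

10 to 9. The C3–C4 bond is cut, ring B opens and the stereocentre disappears. What remains is an achiral dialdehyde on a benzoate. The forward step must make the aryl aldehyde the acyl-anion partner, control the face of the acceptor, and avoid base-induced loss of configuration.

9 to 6, through 7. The aliphatic aldehyde carbon (the future C3) is traced to a vinyl group by C=C cleavage, and the vinyl group to an ethynyl group. A direct SN2 etherification at a tertiary α-halo aldehyde would compete with elimination and conjugate addition, whereas propargylic etherification forms the hindered O1–C2 bond cleanly. The forward steps need a semihydrogenation that stops at the alkene and an oxidative cleavage that spares arene, aryl aldehyde and acetals.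

6 to 3, through 5. Two acetal O–C bonds and the C4a–C4 bond (the formyl group) are cut. A free hydroxyl ortho to the site directs the formylation, and the mirror plane of 3 through the ester carbon and O1 makes the two open ring positions equivalent, so one regioisomer results and O1 is fixed para to the C6 carbon. The forward steps need monoformylation and complete alkylation of two chelated phenols.

3 to 1 and 2. The O1–C2 bond is cut. The 4-hydroxyl of 1 is the only one not hydrogen-bonded to the ester and is the most acidic, so it can be alkylated selectively without a temporary protecting group. The forward step needs O- rather than C-alkylation and monoalkylation.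

## Other disconnections considered

Alternative 1: The cut is the O1–C2 bond of ring B, made while the other ortho oxygen of ring A and the enone are tied up in a flavanone ring. In the forward sense a Brønsted acid activates epoxide A1 and the only free ortho phenol attacks the tertiary epoxide carbon in a 6-endo opening to give A2; a later base-induced retro-oxa-Michael opening of the flavanone ring would release 20.
- In its favour: the C3–O bond is never broken, so the (R) centre would come intact from an asymmetric epoxidation of a trisubstituted olefin; no oxygen has to be removed from C4; and the flavanone ring settles the placement of O1 because only one phenol can reach the epoxide.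
- Against it here: the 5-exo opening at the secondary carbon (a hydroxyisopropyl dihydrobenzofuran, with inversion) competes and is only biased, not excluded, by acid. The olefin precursor of A1 needs a C8-selective prenylation of a ring that also offers C6. The last step is an equilibrium that normally lies on the flavanone side for a ketone flanked by two ortho oxygens, with re-closure possible onto either of them, so 20 would have to be separated from A2 and its linear isomer.
- Comparison: this plan forms a C–O bond and imports the stereocentre, whereas the chosen plan forms C3–C4 and creates the centre in the same event. The epoxide opening rests on better precedent than the carbene step, and the sequence would be clearly shorter; on both points Alternative 1 is the better. The chosen plan is stronger only at the end, where the enone is built last from protected partners and never meets equilibrating base.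

Alternative 2: The cut is the pair of C–O bonds at C3 and C4 (oxygen transfer to a C3=C4 double bond). In the forward sense chromene A3 is epoxidised with (R,R)-N,N'-bis(3,5-di-tert-butylsalicylidene)-1,2-cyclohexanediaminomanganese chloride and NaOCl to the cis epoxide A4, and hydride opening at benzylic C4 then leaves the (3R) alcohol.
- In its favour: 2,2-dimethylchromenes are among the best substrate classes for this epoxidation; A3 lies about three steps from 1 and 2; and the C4 oxygen leaves in the very step that unveils the C3 hydroxyl, so no separate deoxygenation is needed.
- Against it here: an epoxide on so electron-rich a ring ionises easily at C4 and may rearrange or open with loss of enantiomeric purity before it is reduced, and hypochlorite may chlorinate C8.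
- Comparison: both plans reach the same kind of protected chroman-3-ol and use the same symmetry of 1 to place O1. Alternative 2 sets C3 by a reaction established for this ring system and would be about four steps shorter; on precedent and step count it is the better plan, and with acetal in place of methyl ethers it is the sequence held in reserve for step 6. The chosen plan offers in exchange a metal-free, C–C bond-forming ring closure from an achiral dialdehyde and a ketol that is less acid-labile than A4.

Alternative 3: The cut is the C4–C4a bond. In the forward sense Rh2(OAc)4 decomposes the aryloxy diazoketone A5 and the rhodium carbenoid substitutes the ortho ring carbon to close ring B as chroman-3-one A6; an enantioselective ketone reduction (for example the Corey–Bakshi–Shibata reduction) would then set C3.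
- In its favour: both ortho carbons of the symmetric aryl ether are equivalent, so the closure has no regiochemical question; C4 arrives as a methylene; and the ketone is flanked by very different groups (quaternary C2 against the C4 methylene), which suits reagent-controlled reduction.
- Against it here: A5 calls for a diazomethane-type acylation of a hindered acid chloride, a hazard on scale; the carbenoid may add to the arene with ring expansion (Buchner reaction) instead of substituting it; and A6 enolises towards C4 and oxidises readily, so it must be reduced at once.
- Comparison: the plan closes the same ring from the other side of C4 and separates ring closure from stereocontrol. With no deoxygenation to follow it would be about one step shorter, a point in its favour, and its stereo-setting reduction is at least the equal of the chosen key step in precedent. The chosen plan avoids diazo compounds and rhodium.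

Key step: step 6

Assumption: the (5aS,10bR) antipode of the triazolium salt is taken to be the one that directs the new C–C bond to the Re face of the tethered aldehyde; if a first trial shows the opposite sense, the (5aR,10bS) antipode is used and the route is otherwise unchanged.

## Route

Step 1
Reactants: 1 methyl 2,4,6-trihydroxybenzoate; 2 3-chloro-3-methylbut-1-yne
Product: 3 methyl 2,6-dihydroxy-4-[(2-methylbut-3-yn-2-yl)oxy]benzoate
Conditions: 2 (1.1 equiv), CuCl2·2H2O (1 mol%), DBU (1.2 equiv), MeCN, 0 °C
Reagents that add atoms: none
Why: Copper-catalysed propargylic etherification (a copper acetylide of 2 ionises to a copper allenylidene that the phenoxide captures at the tertiary carbon); one equivalent of amidine base deprotonates only the 4-hydroxyl of 1, which is para to the ester and not hydrogen-bonded, so the tertiary O1–C2 ether forms at the right oxygen without a temporary protecting group.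

Step 2
Reactants: 3 methyl 2,6-dihydroxy-4-[(2-methylbut-3-yn-2-yl)oxy]benzoate
Product: 5 methyl 3-formyl-2,6-dihydroxy-4-[(2-methylbut-3-yn-2-yl)oxy]benzoate, via hydroxymethyl phenol 4 (not isolated)
Conditions: MgCl2 (3 equiv), Et3N (6 equiv), (CH2O)n (3 equiv), THF, 65 °C; aq. HCl work-up
Reagents that add atoms: paraformaldehyde (as formaldehyde), C=O
Why: Casnati–Skattebøl ortho-formylation: the magnesium phenoxide of a chelated hydroxyl delivers formaldehyde to the adjacent ring carbon to give 4, whose magnesium alkoxide passes hydride to a second formaldehyde; the two open ring positions of 3 are equivalent by symmetry, so only one monoaldehyde can form, and the new formyl group deactivates the ring towards a second formylation.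

Step 3
Reactants: 5 methyl 3-formyl-2,6-dihydroxy-4-[(2-methylbut-3-yn-2-yl)oxy]benzoate
Product: 6 methyl 3-formyl-2,6-bis(methoxymethoxy)-4-[(2-methylbut-3-yn-2-yl)oxy]benzoate
Conditions: NaH (2.2 equiv), MOMCl (2.5 equiv), DMF, 0 °C to rt
Reagents that add atoms: chloromethyl methyl ether (MOMCl), COCCl
Why: Williamson-type O-alkylation of the two sodium phenoxides with the very reactive chloromethyl ether; full deprotonation is needed because both hydroxyls are chelated, and the hydride is limited to what they consume so that the alkyne C–H is left alone.

Step 4
Reactants: 6 methyl 3-formyl-2,6-bis(methoxymethoxy)-4-[(2-methylbut-3-yn-2-yl)oxy]benzoate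
Product: 7 methyl 3-formyl-2,6-bis(methoxymethoxy)-4-[(2-methylbut-3-en-2-yl)oxy]benzoate
Conditions: H2 (1 atm), 5% Pd/CaCO3 poisoned with Pb(OAc)2, quinoline, EtOAc, rt
Reagents that add atoms: none
Why: Lindlar semihydrogenation of the terminal alkyne to the vinyl group on a poisoned catalyst; aldehyde, ester and acetals are not reduced, and the reaction is stopped after one equivalent of hydrogen.

Step 5
Reactants: 7 methyl 3-formyl-2,6-bis(methoxymethoxy)-4-[(2-methylbut-3-en-2-yl)oxy]benzoate
Product: 9 methyl 3-formyl-2,6-bis(methoxymethoxy)-4-[(2-methyl-1-oxopropan-2-yl)oxy]benzoate, via secondary ozonide 8 (not isolated)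
Conditions: O3, CH2Cl2, −78 °C; then PPh3, −78 °C to rt
Reagents that add atoms: ozone, [O-][O+]=O
Why: Ozonolysis with reductive work-up: the monosubstituted alkene reacts with ozone far faster than the arene, which is deactivated by formyl and ester groups, and PPh3 reduces ozonide 8 to the aldehyde; the α-carbon is quaternary, so the new aldehyde cannot enolise, and 7 is kept cold beforehand because aryl 1,1-dimethylallyl ethers rearrange on heating.

Step 6
Reactants: 9 methyl 3-formyl-2,6-bis(methoxymethoxy)-4-[(2-methyl-1-oxopropan-2-yl)oxy]benzoate
Product: 10 methyl (3S)-3-hydroxy-5,7-bis(methoxymethoxy)-2,2-dimethyl-4-oxochroman-6-carboxylate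
Conditions: (5aS,10bR)-5a,10b-dihydro-2-(pentafluorophenyl)-4H,6H-indeno[2,1-b][1,2,4]triazolo[4,3-d][1,4]oxazinium tetrafluoroborate (10 mol%), Et3N (10 mol%), toluene, 0 °C to rt, argon
Reagents that add atoms: none
Why: Proposed new method: the carbene freed from the triazolium salt adds to the aryl aldehyde of 9, proton transfer gives the Breslow enaminol, this acyl-anion equivalent attacks the tethered aliphatic aldehyde, and collapse of the adduct returns the carbene and leaves α-ketol 10 (intramolecular crossed benzoin); the closest known reaction type is the triazolium-catalysed enantioselective cyclisation of aryl aldehydes onto tethered ketones, which gives 3-hydroxychroman-4-ones with a tertiary carbinol, whereas here the acceptor is an aldehyde and the carbinol is secondary. Ring B closes in the 6-exo-trig mode, the nucleophilic C4 attacking C3 whose C=O lies outside the new ring. C3 is set by the catalyst: the indane-fused backbone shields one face of the enaminol, and the hydrogen bond from the enaminol OH to the acceptor oxygen in the cyclic transition state fixes which face of the acceptor is presented, so that bond formation on the Re face of the aldehyde (O before C2 before H) gives (3S). The aryl aldehyde is expected to be the donor because quaternary C2 makes the aliphatic aldehyde neopentyl-like and non-enolisable, so its carbene adduct is slow to become an enaminol and it serves as the acceptor. A weak amine base in catalytic amount and a non-polar solvent are chosen so that the enolisable C3–H of 10 is not disturbed, and 10 is reduced at once in step 7.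

Step 7
Reactants: 10 methyl (3S)-3-hydroxy-5,7-bis(methoxymethoxy)-2,2-dimethyl-4-oxochroman-6-carboxylate
Product: 11 methyl (3R)-3,4-dihydroxy-5,7-bis(methoxymethoxy)-2,2-dimethylchroman-6-carboxylate (both C4 epimers)
Conditions: NaBH4, MeOH, −20 °C
Reagents that add atoms: none
Why: Borohydride 1,2-reduction of the aryl ketone; the ester is inert, the configuration created at C4 is irrelevant because C4 becomes a methylene in step 8, and fast reduction at low temperature removes the carbonyl that made C3–H enolisable, so C3 is secure from here on (descriptor now R, arrangement in space unchanged).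

Step 8
Reactants: 11 methyl (3R)-3,4-dihydroxy-5,7-bis(methoxymethoxy)-2,2-dimethylchroman-6-carboxylate
Product: 12 methyl (3R)-3-hydroxy-5,7-bis(methoxymethoxy)-2,2-dimethylchroman-6-carboxylate
Conditions: Et3SiH (5 equiv), CF3CO2H (3 equiv), CH2Cl2, −30 to 0 °C; aq. NaHCO3
Reagents that add atoms: none
Why: Ionic hydrogenation (Kursanov–Parnes): acid ionises the C4 hydroxyl to a benzylic cation stabilised by O1 and O5 (ortho) and O7 (para), and the silane delivers hydride to C4; the C3–O bond is not touched, so C3 stays (R), and low temperature with few equivalents of acid is chosen to spare the two acetal ethers.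

Step 9
Reactants: 12 methyl (3R)-3-hydroxy-5,7-bis(methoxymethoxy)-2,2-dimethylchroman-6-carboxylate
Product: 13 (3R)-6-(hydroxymethyl)-5,7-bis(methoxymethoxy)-2,2-dimethylchroman-3-ol
Conditions: LiAlH4, THF, 0 °C to rt; NaOH/H2O work-up
Reagents that add atoms: none
Why: Hydride reduction of the ester to the primary benzylic alcohol; the small aluminium hydride reaches the carbonyl between two ortho substituents, ethers and acetals are inert, and a basic work-up protects the acid-sensitive electron-rich benzylic alcohol.

Step 10
Reactants: 13 (3R)-6-(hydroxymethyl)-5,7-bis(methoxymethoxy)-2,2-dimethylchroman-3-ol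
Product: 14 (3R)-3-hydroxy-5,7-bis(methoxymethoxy)-2,2-dimethylchroman-6-carbaldehyde
Conditions: activated MnO2, CH2Cl2, rt
Reagents that add atoms: none
Why: MnO2 oxidation is selective for benzylic alcohols: the primary benzylic hydroxyl gives the aldehyde without over-oxidation, while the secondary, non-benzylic C3 hydroxyl is not touched.

Step 11
Reactants: 14 (3R)-3-hydroxy-5,7-bis(methoxymethoxy)-2,2-dimethylchroman-6-carbaldehyde
Product: 15 (3R)-6-(1-hydroxyethyl)-5,7-bis(methoxymethoxy)-2,2-dimethylchroman-3-ol (both carbinol epimers)
Conditions: MeMgBr (3 equiv), THF, −78 to 0 °C; aq. NH4Cl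
Reagents that add atoms: methylmagnesium bromide, C[Mg]Br
Why: Grignard addition to the aldehyde; the first equivalent is consumed by the C3 hydroxyl, and the new carbinol centre needs no control because it is oxidised in step 12.

Step 12
Reactants: 15 (3R)-6-(1-hydroxyethyl)-5,7-bis(methoxymethoxy)-2,2-dimethylchroman-3-ol
Product: 16 1-[(3R)-3-hydroxy-5,7-bis(methoxymethoxy)-2,2-dimethylchroman-6-yl]ethan-1-one
Conditions: activated MnO2, CH2Cl2, rt
Reagents that add atoms: none
Why: Second benzylic-selective MnO2 oxidation, now of the secondary benzylic alcohol to the aryl methyl ketone; the C3 hydroxyl again stays as it is.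

Step 13
Reactants: 16 1-[(3R)-3-hydroxy-5,7-bis(methoxymethoxy)-2,2-dimethylchroman-6-yl]ethan-1-one; 17 4-(methoxymethoxy)benzaldehyde
Product: 19 (2E)-1-[(3R)-3-hydroxy-5,7-bis(methoxymethoxy)-2,2-dimethylchroman-6-yl]-3-[4-(methoxymethoxy)phenyl]prop-2-en-1-one, via aldol adduct 18 (not isolated)
Conditions: 17 (1.2 equiv), KOH (aq.), EtOH, rt
Reagents that add atoms: none
Why: Claisen–Schmidt condensation: the methyl ketone enolate adds to the non-enolisable aldehyde 17 to give aldol 18, which loses water by E1cB to the thermodynamically favoured (E)-enone; all phenols are acetal-protected and base-stable, so no oxa-Michael closure to a flavanone can occur.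

Step 14
Reactants: 19 (2E)-1-[(3R)-3-hydroxy-5,7-bis(methoxymethoxy)-2,2-dimethylchroman-6-yl]-3-[4-(methoxymethoxy)phenyl]prop-2-en-1-one
Product: 20 (2E)-1-[(3R)-3,5,7-trihydroxy-2,2-dimethylchroman-6-yl]-3-(4-hydroxyphenyl)prop-2-en-1-one
Conditions: aq. HCl (few equiv), MeOH, rt, close monitoring; NaHCO3
Reagents that add atoms: none
Why: Acid-catalysed acetal exchange with methanol removes the three methoxymethyl groups (those ortho to the ketone fastest); room temperature and prompt neutralisation limit acid-promoted addition of the freed ortho hydroxyls to the enone, and the tertiary ether, the C3 carbinol and the (E)-alkene are not affected.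

## Compound list

1 | methyl 2,4,6-trihydroxybenzoate | COC(=O)c1c(O)cc(O)cc1O | starting material
2 | 3-chloro-3-methylbut-1-yne | CC(C)(Cl)C#C | starting material
3 | methyl 2,6-dihydroxy-4-[(2-methylbut-3-yn-2-yl)oxy]benzoate | COC(=O)c1c(O)cc(OC(C)(C)C#C)cc1O | intermediate
4 | methyl 2,6-dihydroxy-3-(hydroxymethyl)-4-[(2-methylbut-3-yn-2-yl)oxy]benzoate (hydroxymethyl phenol, present as its magnesium salt) | COC(=O)c1c(O)cc(OC(C)(C)C#C)c(CO)c1O | intermediate
5 | methyl 3-formyl-2,6-dihydroxy-4-[(2-methylbut-3-yn-2-yl)oxy]benzoate | COC(=O)c1c(O)cc(OC(C)(C)C#C)c(C=O)c1O | intermediate
6 | methyl 3-formyl-2,6-bis(methoxymethoxy)-4-[(2-methylbut-3-yn-2-yl)oxy]benzoate | COC(=O)c1c(OCOC)cc(OC(C)(C)C#C)c(C=O)c1OCOC | intermediate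
7 | methyl 3-formyl-2,6-bis(methoxymethoxy)-4-[(2-methylbut-3-en-2-yl)oxy]benzoate | COC(=O)c1c(OCOC)cc(OC(C)(C)C=C)c(C=O)c1OCOC | intermediate
8 | methyl 3-formyl-2,6-bis(methoxymethoxy)-4-{[2-(1,2,4-trioxolan-3-yl)propan-2-yl]oxy}benzoate (secondary ozonide) | COC(=O)c1c(OCOC)cc(OC(C)(C)C2OCOO2)c(C=O)c1OCOC | intermediate
9 | methyl 3-formyl-2,6-bis(methoxymethoxy)-4-[(2-methyl-1-oxopropan-2-yl)oxy]benzoate | COC(=O)c1c(OCOC)cc(OC(C)(C)C=O)c(C=O)c1OCOC | intermediate
10 | methyl (3S)-3-hydroxy-5,7-bis(methoxymethoxy)-2,2-dimethyl-4-oxochroman-6-carboxylate | COC(=O)c1c(OCOC)cc2OC(C)(C)[C@H](O)C(=O)c2c1OCOC | intermediate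
11 | methyl (3R)-3,4-dihydroxy-5,7-bis(methoxymethoxy)-2,2-dimethylchroman-6-carboxylate (both C4 epimers) | COC(=O)c1c(OCOC)cc2OC(C)(C)[C@H](O)C(O)c2c1OCOC | intermediate
12 | methyl (3R)-3-hydroxy-5,7-bis(methoxymethoxy)-2,2-dimethylchroman-6-carboxylate | COC(=O)c1c(OCOC)cc2OC(C)(C)[C@H](O)Cc2c1OCOC | intermediate
13 | (3R)-6-(hydroxymethyl)-5,7-bis(methoxymethoxy)-2,2-dimethylchroman-3-ol | OCc1c(OCOC)cc2OC(C)(C)[C@H](O)Cc2c1OCOC | intermediate
14 | (3R)-3-hydroxy-5,7-bis(methoxymethoxy)-2,2-dimethylchroman-6-carbaldehyde | O=Cc1c(OCOC)cc2OC(C)(C)[C@H](O)Cc2c1OCOC | intermediate
15 | (3R)-6-(1-hydroxyethyl)-5,7-bis(methoxymethoxy)-2,2-dimethylchroman-3-ol (both carbinol epimers) | CC(O)c1c(OCOC)cc2OC(C)(C)[C@H](O)Cc2c1OCOC | intermediate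
16 | 1-[(3R)-3-hydroxy-5,7-bis(methoxymethoxy)-2,2-dimethylchroman-6-yl]ethan-1-one | CC(=O)c1c(OCOC)cc2OC(C)(C)[C@H](O)Cc2c1OCOC | intermediate
17 | 4-(methoxymethoxy)benzaldehyde | COCOc1ccc(C=O)cc1 | starting material
18 | 3-hydroxy-1-[(3R)-3-hydroxy-5,7-bis(methoxymethoxy)-2,2-dimethylchroman-6-yl]-3-[4-(methoxymethoxy)phenyl]propan-1-one (both carbinol epimers) | COCOc1ccc(C(O)CC(=O)c2c(OCOC)cc3OC(C)(C)[C@H](O)Cc3c2OCOC)cc1 | intermediate
19 | (2E)-1-[(3R)-3-hydroxy-5,7-bis(methoxymethoxy)-2,2-dimethylchroman-6-yl]-3-[4-(methoxymethoxy)phenyl]prop-2-en-1-one | COCOc1ccc(/C=C/C(=O)c2c(OCOC)cc3OC(C)(C)[C@H](O)Cc3c2OCOC)cc1 | intermediate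
20 | (2E)-1-[(3R)-3,5,7-trihydroxy-2,2-dimethylchroman-6-yl]-3-(4-hydroxyphenyl)prop-2-en-1-one | CC1(C)Oc2cc(O)c(C(=O)/C=C/c3ccc(O)cc3)c(O)c2C[C@H]1O | target

## Step count and least certain steps

Total: 14 steps. Longest linear sequence: 14 steps, from 1 to 20; 2 and 17 are purchased.

**Step 6 (key step, beyond precedent).**
- The carbene may engage the aliphatic aldehyde instead. The enaminol formed there can expel the electron-poor aryloxide from C2, ending in acyl transfer to the phenoxide (an internal redox esterification) and loss of the tether; α-aryloxy aldehydes are prone to this elimination.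
- Turnover may be slow, because the aryl aldehyde is electron-rich and flanked by two ortho oxygens, which disfavours both carbene addition and enaminol formation.
- Enantiomeric purity may erode by base-mediated enolisation of C3–H or by carbene-mediated reversal of the benzoin.
- Fallback (known chemistry only), setting out from 3 and rejoining at 13: both hydroxyls of 3 are converted to acetals (NaH, MOMCl, DMF) to give methyl 2,6-bis(methoxymethoxy)-4-[(2-methylbut-3-yn-2-yl)oxy]benzoate F1. Heating in xylene at about 140 °C brings about the aryl propargyl ether Claisen rearrangement, 1,5-hydrogen shift and 6π electrocyclisation to methyl 5,7-bis(methoxymethoxy)-2,2-dimethyl-2H-chromene-6-carboxylate F2; the two ortho carbons are equivalent and only the ether oxygen is free to close. Jacobsen epoxidation with (R,R)-N,N'-bis(3,5-di-tert-butylsalicylidene)-1,2-cyclohexanediaminomanganese chloride, NaOCl and 4-phenylpyridine N-oxide in CH2Cl2 at 0 °C gives methyl (3R,4R)-3,4-epoxy-5,7-bis(methoxymethoxy)-2,2-dimethylchroman-6-carboxylate F3. LiAlH4 in THF then delivers hydride to benzylic C4 of the epoxide and reduces the ester in the same flask, which gives 13 with C3 already (R).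

**Step 2.**
- A second formylation at the remaining ring position may occur through the other magnesium phenoxide.
- Conversion may be incomplete because both phenols are tied up in chelates with the ester.
- The tertiary propargylic ether may ionise under the Lewis-acidic magnesium salt on prolonged heating.
- Fallback, setting out from 1 and rejoining at 6 (it also replaces steps 1 and 3): selective 4-O-benzylation (BnBr, K2CO3, acetone) gives methyl 4-(benzyloxy)-2,6-dihydroxybenzoate F4. NaH and MOMCl in DMF give methyl 4-(benzyloxy)-2,6-bis(methoxymethoxy)benzoate F5. Hydrogenolysis (H2, 10% Pd/C, EtOAc) gives methyl 4-hydroxy-2,6-bis(methoxymethoxy)benzoate F6. The same magnesium-mediated formylation, now directed by a single free phenol, gives methyl 3-formyl-4-hydroxy-2,6-bis(methoxymethoxy)benzoate F7. Copper-catalysed etherification of this acidic ortho-formyl phenol with 2 (CuCl2·2H2O, DBU, MeCN) then gives 6.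

**Step 8.**
- One or both acetal ethers may be lost, followed by C-alkylation of the electron-rich ring by the methoxymethyl cation, since the acid that ionises C4 can also protonate the acetals.
- A 1,2-hydride shift from C3 to the C4 cation (pinacol type) would destroy the stereocentre; it is disfavoured by the high stability of the cation.
- Fallback, from 11 back to 12: the cleavage is accepted instead of avoided. Et3SiH in excess with CF3CO2H in CH2Cl2 at rt removes the C4 oxygen and both acetals, the silane also scavenging the methoxymethyl cations, to give methyl (3R)-3,5,7-trihydroxy-2,2-dimethylchroman-6-carboxylate F8. NaH (2.1 equiv) and MOMCl in DMF then re-protect the two phenoxides, which are far more acidic than the hindered C3 alcohol, and return 12.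

**Step 14.**
- Acid-promoted conjugate addition of a freed ortho hydroxyl to the enone (flavanone formation) may consume the chalcone while the last acetal is still being cleaved.
- Fallback, from 14 to 20, in which the enone is made after the phenols are freed: aq. HCl in MeOH cleaves the two acetals of 14 to give (3R)-3,5,7-trihydroxy-2,2-dimethylchroman-6-carbaldehyde F9. Chelation-assisted hydroacylation of 4-ethynylphenol F10 (purchased) with [Rh(cod)Cl]2, 1,1'-bis(diphenylphosphino)ferrocene and Na2CO3 in toluene at 80–110 °C should then add the aldehyde C–H across the alkyne to give the linear (E)-enone 20. Branched regiochemistry and alkyne oligomerisation are the risks of this variant.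

## Further compounds

F1 | step 6 | methyl 2,6-bis(methoxymethoxy)-4-[(2-methylbut-3-yn-2-yl)oxy]benzoate | COC(=O)c1c(OCOC)cc(OC(C)(C)C#C)cc1OCOC
F2 | step 6 | methyl 5,7-bis(methoxymethoxy)-2,2-dimethyl-2H-chromene-6-carboxylate | COC(=O)c1c(OCOC)cc2OC(C)(C)C=Cc2c1OCOC
F3 | step 6 | methyl (3R,4R)-3,4-epoxy-5,7-bis(methoxymethoxy)-2,2-dimethylchroman-6-carboxylate | COC(=O)c1c(OCOC)cc2OC(C)(C)[C@@H]3O[C@@H]3c2c1OCOC
F4 | step 2 | methyl 4-(benzyloxy)-2,6-dihydroxybenzoate | COC(=O)c1c(O)cc(OCc2ccccc2)cc1O
F5 | step 2 | methyl 4-(benzyloxy)-2,6-bis(methoxymethoxy)benzoate | COC(=O)c1c(OCOC)cc(OCc2ccccc2)cc1OCOC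
F6 | step 2 | methyl 4-hydroxy-2,6-bis(methoxymethoxy)benzoate | COC(=O)c1c(OCOC)cc(O)cc1OCOC
F7 | step 2 | methyl 3-formyl-4-hydroxy-2,6-bis(methoxymethoxy)benzoate | COC(=O)c1c(OCOC)cc(O)c(C=O)c1OCOC
F8 | step 8 | methyl (3R)-3,5,7-trihydroxy-2,2-dimethylchroman-6-carboxylate | COC(=O)c1c(O)cc2OC(C)(C)[C@H](O)Cc2c1O
F9 | step 14 | (3R)-3,5,7-trihydroxy-2,2-dimethylchroman-6-carbaldehyde | O=Cc1c(O)cc2OC(C)(C)[C@H](O)Cc2c1O
F10 | step 14 | 4-ethynylphenol (purchased) | C#Cc1ccc(O)cc1
A1 | alternative 1 | 8-{[(2R)-3,3-dimethyloxiran-2-yl]methyl}-5,7-dihydroxy-2-(4-hydroxyphenyl)chroman-4-one (mixture at C2) | O=C1CC(c2ccc(O)cc2)Oc2c(C[C@H]3OC3(C)C)c(O)cc(O)c21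
A2 | alternative 1 | angular (3''R)-3''-hydroxy-2'',2''-dimethyldihydropyrano flavanone fused at C8 and O7, with 5-hydroxy and 2-(4-hydroxyphenyl) groups (mixture at C2) | O=C1CC(c2ccc(O)cc2)Oc2c3c(cc(O)c21)OC(C)(C)[C@H](O)C3
A3 | alternative 2 | methyl 5,7-dimethoxy-2,2-dimethyl-2H-chromene-6-carboxylate | COC(=O)c1c(OC)cc2OC(C)(C)C=Cc2c1OC
A4 | alternative 2 | methyl (3R,4R)-3,4-epoxy-5,7-dimethoxy-2,2-dimethylchroman-6-carboxylate | COC(=O)c1c(OC)cc2OC(C)(C)[C@@H]3O[C@@H]3c2c1OC
A5 | alternative 3 | methyl 4-[(4-diazo-2-methyl-3-oxobutan-2-yl)oxy]-2,6-dimethoxybenzoate | COC(=O)c1c(OC)cc(OC(C)(C)C(=O)C=[N+]=[N-])cc1OC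
A6 | alternative 3 | methyl 5,7-dimethoxy-2,2-dimethyl-3-oxochroman-6-carboxylate | COC(=O)c1c(OC)cc2OC(C)(C)C(=O)Cc2c1OC
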